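## Retrosynthetic overview
1. The benzyl ester is removed last. The depside C–O bond is cut into the ring A acid (2,4-dimethoxy-6-pentylbenzoic acid) and the ring B phenol (benzyl 2-heptyl-4-hydroxy-6-methoxybenzoate).
2. Each resorcylate ring comes from a 6-alkyl-2-hydroxy-4-oxocyclohex-2-ene-1-carboxylate by bromination–dehydrobromination.
3. Each cyclohexenone comes from an intermolecular Michael addition of dimethyl malonate to an (E)-alk-3-en-2-one. This is the key C–C bond, the future C1–C6 of the arene. A Dieckmann/Claisen closure follows in the same flask.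
4. Non-3-en-2-one is bought. Undec-3-en-2-one is made from octanal and the acetonylidene ylide.
5. Ring order: ring A (steps 1–4), ring B (steps 5–12), union (step 13), deprotection (step 14).

Assumption: the SMILES holds no stereocentre and no stereogenic double bond, so the target is achiral. The stereocentres of the cyclohexenone intermediates are racemic and are erased on aromatisation.

## Route

Step 1
Reactants: 1 (E)-non-3-en-2-one; 2 dimethyl malonate
Product: 4 methyl 2-hydroxy-4-oxo-6-pentylcyclohex-2-ene-1-carboxylate, via Michael adduct 3 (not isolated)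
Conditions: NaOMe (1.2 equiv), 2 (1.2 equiv), MeOH, 0 °C → reflux, 4 h; then aq. HCl to pH 3, 0 °C
Reagents that add atoms: none
Why: The soft malonate anion adds 1,4 to the enone (intermolecular Michael addition), the methyl-ketone enolate then closes onto one ester (Dieckmann-type Claisen condensation) driven by the stabilised 1,3-dione enolate, and the two new stereocentres are racemic and vanish in step 2.

Step 2
Reactants: 4 methyl 2-hydroxy-4-oxo-6-pentylcyclohex-2-ene-1-carboxylate
Product: 6 methyl 2,4-dihydroxy-6-pentylbenzoate, via 3-bromo enol 5 (not isolated)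
Conditions: Br2 (1.0 equiv), DMF, 0 °C, 1 h; then 80 °C, 12 h
Reagents that add atoms: bromine, BrBr (its bromine stands only in 5 and leaves again as HBr; none remains in 6)
Why: Electrophilic bromination of the enolised 1,3-dione followed by thermal loss of HBr in hot DMF with tautomerisation to the phenol form (bromination–dehydrobromination aromatisation) gives the arene, and exactly one equivalent of Br2 at no more than 80 °C avoids ring bromination and ester loss.

Step 3
Reactants: 6 methyl 2,4-dihydroxy-6-pentylbenzoate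
Product: 7 methyl 2,4-dimethoxy-6-pentylbenzoate
Conditions: MeI (4 equiv), K2CO3 (4 equiv), DMF, 40 °C, 16 h
Reagents that add atoms: iodomethane, CI
Why: In this Williamson ether synthesis, excess MeI and carbonate in a dipolar aprotic solvent methylate both phenols, including the hydrogen-bonded ortho-OH, and leave the ester untouched.

Step 4
Reactants: 7 methyl 2,4-dimethoxy-6-pentylbenzoate
Product: 8 2,4-dimethoxy-6-pentylbenzoic acid
Conditions: KOH (10 equiv), DMSO/H2O 4:1, 100 °C, 16 h; then 2 M HCl, 0 °C
Reagents that add atoms: potassium hydroxide, [K+].[OH-] (its oxygen becomes the new carboxyl oxygen)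
Why: In this saponification, poorly solvated hydroxide in hot aqueous DMSO overcomes the di-ortho hindrance, the aryl methyl ethers are inert, and cold acidification avoids protodecarboxylation.

Step 5
Reactants: 9 octanal; 10 1-(triphenylphosphoranylidene)propan-2-one
Product: 11 (E)-undec-3-en-2-one
Conditions: 10 (1.1 equiv), CH2Cl2, rt → reflux, 16 h
Reagents that add atoms: none
Why: The Wittig olefination with a stabilised ylide gives the E-enone under neutral conditions without self-aldol of octanal, and the alkene geometry is consumed in step 6.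

Step 6
Reactants: 11 (E)-undec-3-en-2-one; 2 dimethyl malonate
Product: 13 methyl 6-heptyl-2-hydroxy-4-oxocyclohex-2-ene-1-carboxylate, via Michael adduct 12 (not isolated)
Conditions: NaOMe (1.2 equiv), 2 (1.2 equiv), MeOH, 0 °C → reflux, 4 h; then aq. HCl to pH 3, 0 °C
Reagents that add atoms: none
Why: The same intermolecular Michael addition and Dieckmann-type Claisen closure as in step 1 builds the ring B carbocycle with alkyl, ester and both oxygens already in place, and the racemic stereocentres are erased in step 7.

Step 7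
Reactants: 13 methyl 6-heptyl-2-hydroxy-4-oxocyclohex-2-ene-1-carboxylate
Product: 15 methyl 2-heptyl-4,6-dihydroxybenzoate, via 3-bromo enol 14 (not isolated)
Conditions: Br2 (1.0 equiv), DMF, 0 °C, 1 h; then 80 °C, 12 h
Reagents that add atoms: bromine, BrBr (its bromine stands only in 14 and leaves again as HBr; none remains in 15)
Why: This is the bromination–dehydrobromination aromatisation of step 2, and the longer alkyl chain plays no part in it.

Step 8
Reactants: 15 methyl 2-heptyl-4,6-dihydroxybenzoate
Product: 16 methyl 4-(benzyloxy)-2-heptyl-6-hydroxybenzoate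
Conditions: BnBr (1.05 equiv), K2CO3 (1.2 equiv), acetone, reflux, 8 h
Reagents that add atoms: benzyl bromide, BrCc1ccccc1
Why: This Williamson etherification is regioselective because the para-OH is free and more acidic, whereas the ortho-OH is tied up in a hydrogen bond to the ester carbonyl and stays unreacted with one equivalent of halide.

Step 9
Reactants: 16 methyl 4-(benzyloxy)-2-heptyl-6-hydroxybenzoate
Product: 17 methyl 4-(benzyloxy)-2-heptyl-6-methoxybenzoate
Conditions: MeI (3 equiv), K2CO3 (3 equiv), DMF, 50 °C, 16 h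
Reagents that add atoms: iodomethane, CI
Why: Under more forcing Williamson conditions, excess MeI methylates the only remaining, chelated phenol, and the benzyl ether and ester are inert.

Step 10
Reactants: 17 methyl 4-(benzyloxy)-2-heptyl-6-methoxybenzoate
Product: 18 4-(benzyloxy)-2-heptyl-6-methoxybenzoic acid
Conditions: KOH (10 equiv), DMSO/H2O 4:1, 100 °C, 16 h; then 2 M HCl, 0 °C
Reagents that add atoms: potassium hydroxide, [K+].[OH-] (its oxygen becomes the new carboxyl oxygen)
Why: The hindered ester is saponified as in step 4, and both the benzyl and the methyl aryl ether are stable to hot hydroxide.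

Step 11
Reactants: 18 4-(benzyloxy)-2-heptyl-6-methoxybenzoic acid
Product: 19 2-heptyl-4-hydroxy-6-methoxybenzoic acid
Conditions: H2 (1 atm), 10% Pd/C, EtOAc, rt, 3 h; concentrate below 30 °C
Reagents that add atoms: none
Why: Catalytic hydrogenolysis cleaves only the benzylic C–O bond under neutral, cold conditions that do not decarboxylate the hydroxy acid.

Step 12
Reactants: 19 2-heptyl-4-hydroxy-6-methoxybenzoic acid
Product: 20 benzyl 2-heptyl-4-hydroxy-6-methoxybenzoate
Conditions: BnBr (1.05 equiv), KHCO3 (1.2 equiv), DMF, rt → 40 °C, 16 h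
Reagents that add atoms: benzyl bromide, BrCc1ccccc1
Why: This SN2 carboxylate alkylation is chemoselective because KHCO3 deprotonates the acid (pKa about 4) but not the phenol (pKa about 9–10), so only the ester forms.

Step 13
Reactants: 8 2,4-dimethoxy-6-pentylbenzoic acid; 20 benzyl 2-heptyl-4-hydroxy-6-methoxybenzoate
Product: 22 benzyl 4-[(2,4-dimethoxy-6-pentylbenzoyl)oxy]-2-heptyl-6-methoxybenzoate, via mixed anhydride 21 (not isolated)
Conditions: (CF3CO)2O (4 equiv), dry toluene, 0 °C → rt, 4 h
Reagents that add atoms: trifluoroacetic anhydride, O=C(OC(=O)C(F)(F)F)C(F)(F)F (its CF3CO group stands only in 21; none remains in 22)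
Why: In this mixed-anhydride esterification, the electron-rich hindered aroyl trifluoroacetate ionises easily toward an acylium ion, which sidesteps the steric block to tetrahedral addition and acylates the only free OH of 20.

Step 14
Reactants: 22 benzyl 4-[(2,4-dimethoxy-6-pentylbenzoyl)oxy]-2-heptyl-6-methoxybenzoate
Product: 23 4-[(2,4-dimethoxy-6-pentylbenzoyl)oxy]-2-heptyl-6-methoxybenzoic acid
Conditions: H2 (1 atm), 10% Pd/C, EtOAc, rt, 2 h
Reagents that add atoms: none
Why: Catalytic hydrogenolysis of the benzyl ester is neutral and free of nucleophiles, so the aryl ester link and the methyl ethers survive.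

## Compound list
1 | (E)-non-3-en-2-one | CCCCC/C=C/C(C)=O | starting material
2 | dimethyl malonate | COC(=O)CC(=O)OC | starting material
3 | dimethyl 2-(2-oxononan-4-yl)propanedioate (racemic) | CCCCCC(CC(C)=O)C(C(=O)OC)C(=O)OC | intermediate (not isolated)
4 | methyl 2-hydroxy-4-oxo-6-pentylcyclohex-2-ene-1-carboxylate (racemic, C1 epimers) | CCCCCC1CC(=O)C=C(O)C1C(=O)OC | intermediate
5 | methyl 3-bromo-2-hydroxy-4-oxo-6-pentylcyclohex-2-ene-1-carboxylate (racemic) | CCCCCC1CC(=O)C(Br)=C(O)C1C(=O)OC | intermediate (not isolated)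
6 | methyl 2,4-dihydroxy-6-pentylbenzoate | CCCCCc1cc(O)cc(O)c1C(=O)OC | intermediate
7 | methyl 2,4-dimethoxy-6-pentylbenzoate | CCCCCc1cc(OC)cc(OC)c1C(=O)OC | intermediate
8 | 2,4-dimethoxy-6-pentylbenzoic acid | CCCCCc1cc(OC)cc(OC)c1C(=O)O | intermediate
9 | octanal | CCCCCCCC=O | starting material
10 | 1-(triphenylphosphoranylidene)propan-2-one | CC(=O)C=P(c1ccccc1)(c1ccccc1)c1ccccc1 | starting material
11 | (E)-undec-3-en-2-one | CCCCCCC/C=C/C(C)=O | intermediate
12 | dimethyl 2-(2-oxoundecan-4-yl)propanedioate (racemic) | CCCCCCCC(CC(C)=O)C(C(=O)OC)C(=O)OC | intermediate (not isolated)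
13 | methyl 6-heptyl-2-hydroxy-4-oxocyclohex-2-ene-1-carboxylate (racemic, C1 epimers) | CCCCCCCC1CC(=O)C=C(O)C1C(=O)OC | intermediate
14 | methyl 3-bromo-6-heptyl-2-hydroxy-4-oxocyclohex-2-ene-1-carboxylate (racemic) | CCCCCCCC1CC(=O)C(Br)=C(O)C1C(=O)OC | intermediate (not isolated)
15 | methyl 2-heptyl-4,6-dihydroxybenzoate | CCCCCCCc1cc(O)cc(O)c1C(=O)OC | intermediate
16 | methyl 4-(benzyloxy)-2-heptyl-6-hydroxybenzoate | CCCCCCCc1cc(OCc2ccccc2)cc(O)c1C(=O)OC | intermediate
17 | methyl 4-(benzyloxy)-2-heptyl-6-methoxybenzoate | CCCCCCCc1cc(OCc2ccccc2)cc(OC)c1C(=O)OC | intermediate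
18 | 4-(benzyloxy)-2-heptyl-6-methoxybenzoic acid | CCCCCCCc1cc(OCc2ccccc2)cc(OC)c1C(=O)O | intermediate
19 | 2-heptyl-4-hydroxy-6-methoxybenzoic acid | CCCCCCCc1cc(O)cc(OC)c1C(=O)O | intermediate
20 | benzyl 2-heptyl-4-hydroxy-6-methoxybenzoate | CCCCCCCc1cc(O)cc(OC)c1C(=O)OCc2ccccc2 | intermediate
21 | 2,4-dimethoxy-6-pentylbenzoic trifluoroacetic anhydride | CCCCCc1cc(OC)cc(OC)c1C(=O)OC(=O)C(F)(F)F | intermediate (not isolated)
22 | benzyl 4-[(2,4-dimethoxy-6-pentylbenzoyl)oxy]-2-heptyl-6-methoxybenzoate | CCCCCCCc1cc(OC(=O)c2c(CCCCC)cc(OC)cc2OC)cc(OC)c1C(=O)OCc3ccccc3 | intermediate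
23 | 4-[(2,4-dimethoxy-6-pentylbenzoyl)oxy]-2-heptyl-6-methoxybenzoic acid (achiral) | CCCCCCCc1cc(OC(=O)c2c(CCCCC)cc(OC)cc2OC)cc(OC)c1C(=O)O | target

## Count and risks
Total steps: 14. Longest linear sequence: 10 steps (steps 5–14, from octanal).

**Step 13.** A di-ortho-substituted acid has to acylate a moderately nucleophilic phenol, and trifluoroacetylation of 20 or C-acylation can compete.
- The fallback sets out from 8 (together with 20) and comes back at 22.
- Acid 8 is turned with (COCl)2 and catalytic DMF in CH2Cl2 into isolable 2,4-dimethoxy-6-pentylbenzoyl chloride F1.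
- Separately, 20 is deprotonated with NaH in THF at 0 °C to sodium 4-[(benzyloxy)carbonyl]-3-heptyl-5-methoxyphenolate F2.
- Adding F1 to F2 (0 °C → rt) gives 22.
- A preformed strong nucleophile and an isolated acyl halide under basic conditions thus replace the acid-side acylium chemistry.

**Step 7.** The yield is typically moderate, and over-bromination or ester loss in hot HBr/DMF is possible. Step 2 is the same reaction on the well-known pentyl series.
- The fallback sets out from 13 and comes back at 16, so steps 7 and 8 are both bypassed.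
- 13 is condensed with benzyl alcohol (cat. p-TsOH, toluene, Dean–Stark) at the less hindered C4 carbonyl. This gives the vinylogous ester methyl 4-(benzyloxy)-6-heptyl-2-oxocyclohex-3-ene-1-carboxylate F3.
- Its β-keto ester carbon is selenenylated (NaH, THF, 0 °C; then PhSeCl), anti to the heptyl group. The product is methyl 4-(benzyloxy)-6-heptyl-2-oxo-1-(phenylselanyl)cyclohex-3-ene-1-carboxylate F4.
- H2O2 in CH2Cl2 at 0 °C gives methyl 4-(benzyloxy)-6-heptyl-2-oxo-1-(phenylseleninyl)cyclohex-3-ene-1-carboxylate F5.
- F5 undergoes syn-elimination toward the cis C6–H below room temperature and enolises to 16.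

**Step 10.** Hydrolysis of the di-ortho-hindered ester may be sluggish, and the electron-rich acid can decarboxylate on work-up. Step 4 is its twin.
- The fallback sets out from 17 and comes back at 18.
- The ester is reduced with LiAlH4 (THF, 0 °C → reflux) to [4-(benzyloxy)-2-heptyl-6-methoxyphenyl]methanol F6.
- F6 is oxidised with MnO2 (CH2Cl2, rt) to 4-(benzyloxy)-2-heptyl-6-methoxybenzaldehyde F7.
- A Pinnick oxidation (NaClO2, NaH2PO4, 2-methylbut-2-ene, t-BuOH/H2O, rt) then gives 18 under mild, nearly neutral conditions.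

## Further compounds
F1 | step 13 | 2,4-dimethoxy-6-pentylbenzoyl chloride | CCCCCc1cc(OC)cc(OC)c1C(=O)Cl
F2 | step 13 | sodium 4-[(benzyloxy)carbonyl]-3-heptyl-5-methoxyphenolate | CCCCCCCc1cc([O-])cc(OC)c1C(=O)OCc2ccccc2.[Na+]
F3 | step 7 | methyl 4-(benzyloxy)-6-heptyl-2-oxocyclohex-3-ene-1-carboxylate (racemic) | CCCCCCCC1CC(OCc2ccccc2)=CC(=O)C1C(=O)OC
F4 | step 7 | methyl 4-(benzyloxy)-6-heptyl-2-oxo-1-(phenylselanyl)cyclohex-3-ene-1-carboxylate (racemic) | CCCCCCCC1CC(OCc2ccccc2)=CC(=O)C1([Se]c3ccccc3)C(=O)OC
F5 | step 7 | methyl 4-(benzyloxy)-6-heptyl-2-oxo-1-(phenylseleninyl)cyclohex-3-ene-1-carboxylate (racemic) | CCCCCCCC1CC(OCc2ccccc2)=CC(=O)C1([Se](=O)c3ccccc3)C(=O)OC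
F6 | step 10 | [4-(benzyloxy)-2-heptyl-6-methoxyphenyl]methanol | CCCCCCCc1cc(OCc2ccccc2)cc(OC)c1CO
F7 | step 10 | 4-(benzyloxy)-2-heptyl-6-methoxybenzaldehyde | CCCCCCCc1cc(OCc2ccccc2)cc(OC)c1C=O
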